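## The problem

The target is a spiro N,O-ketal. Its quaternary carbon C3 belongs to a 4-methoxyisoindolin-1-one (ring A the benzene; ring B the lactam with carbonyl C1, nitrogen N2 and C3). The same carbon is C2 of a 2H-naphtho[1,8-bc]furan (ring C): it is bonded to naphthalene C8′ and, through the peri oxygen O1′, to C1′. The naphthalene (numbered as in 3-methylnaphthalene-1,7-diol) carries a free hydroxyl at C7′, ortho to the spiro junction, and a methyl at C3′; N2 carries a 2-hydroxyethyl chain. C3 is the only stereocentre (R) and bears O, N and two aryl carbons, so no other centre can relay chirality to it; it must come from a catalyst or a resolution. It is also crowded, lying between the methoxy-flanked ring-A carbon C3a and a naphthalene carbon flanked by O7′ and the peri oxygen. In the oxidation state of the target C3 is labile: acid can expel the peri aryloxide with help from N2 (N-acyliminium ion), and base acting on the 7′-hydroxyl can open ring C through an ortho-quinone methide. Either event planarises C3, and the free naphthol is also easily oxidised. The phenol therefore has to stay masked through every oxidising or basic operation, and the last steps must be neutral. The enabling feature is that C3 sits on ring A next to C7a, which carries the C1 carbonyl. If N2 is replaced by a carbonyl carbon, C3 becomes the α-carbon of an α-aryloxy-α,α-diarylacetamide with an ortho carboxyl group; that centre has no donor lone pair and can only ionise to an acyl-destabilised cation, so it is configurationally robust. A Hofmann rearrangement then moves C3 from carbon to nitrogen with retention, and the ortho acid captures the isocyanate to close ring B.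

## Retrosynthesis

**Target 29 to bis-benzyl ether 28.** The two O–benzyl bonds are cut last. Hydrogenolysis is the only deprotection here that needs neither acid nor base, which is why benzyl is preferred to silyl or acetal groups on both oxygens. The precursor is no simpler, but it is stable to everything that precedes it.

**28 to lactam 25 and triflate 27.** The N2–CH2 bond is cut. The nitrogen is born as N–H in the rearrangement (a primary amide is required there), so the side chain can only follow it. The forward step must be fast at low temperature so that the amidate does not live long enough to expel the peri aryloxide; hence triflate 27, made from 2-(benzyloxy)ethanol 26, and not a halide.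

**25 to amide acid 22 (key disconnection).** The C3–N2 and N2–C1 bonds are cut and a carbonyl carbon is reinserted between nitrogen and C3. The neighbouring cuts (C3–N by addition of an amide to a quinone methide or acyliminium ion, or C3–O last) would all create the stereocentre by an ionisation that can run backwards. This cut transfers an existing, resolved centre stereospecifically. The precursor has lost the N,O-ketal altogether and is an ordinary acid and primary amide. The forward reaction must go with retention and with internal capture of the isocyanate.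

**22 to imide 20, and 20 to racemate 19.** The acid/amide pair is the hydrolysis product of a six-membered imide, so the C1–N bond is reconnected. One nitrogen then serves both carbonyls, and the imide doubles as the protecting group that keeps the ring-A carboxyl from interfering earlier. The pivaloyloxymethyl group on nitrogen falls off in the same basic operation. Hydroxide must attack the unhindered aroyl carbonyl, not the one buried next to the spiro centre. The single enantiomer is taken at 19 by chromatographic resolution. This is the first compound in which the centre is locked (O7′ benzylated, C3 attached to a carbonyl), and it is neutral and rigid. A catalytic asymmetric ring-C closure one step earlier is deliberately not relied on, because its free-phenol product can reopen under the same acid.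

**19 to phenol 17 to carbinol 14.** The two caps are removed (N–CH2 and O7′–CH2), then the C3–O1′ bond of ring C is cut. Forward, the tertiary alcohol 14 loses its peri acetate and water and closes through ortho-quinone methide 16. Keeping both carboxyl carbons in the imide is what makes this cut viable: a free or esterified ring-A carboxyl would capture the same cation as a phthalide, which is the thermodynamic sink of the open-chain diester variant.

**14 to trione 6 and naphthol 13.** The C3–C8′ bond is cut as a Friedel–Crafts hydroxyalkylation. The C4 ketone of 6 is activated by the adjacent imide carbonyl in the way isatin and ninhydrin are. In 13 the free β-naphthol oxygen O7′ directs to the adjacent α-position C8′, and the acetate on O1′ silences C2′ and C4′, which would win in the free diol. An organometallic addition is the alternative and is kept as the fallback.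

**6 to 5 to 4 to indanone 1 and diethyl oxalate 2.** The ketone comes from the activated methylene of homophthalimide 5, the imide from homophthalic acid 4, and 4 from oxidative opening of 4-methoxy-1-indanone 1 through its oxalyl derivative 3. The ring-A substitution pattern is fixed by the starting material.

**13 to 12 to 11 to 10 to 9 to aldehyde 7 and succinate 8.** The naphthalene is built by a Stobbe condensation and cyclisation, which places the acetoxy group, the ester (later the methyl) and the benzyloxy group unambiguously. Reduction, acetylation and one hydrogenolysis convert ester 10 into 13, unmasking O7′ and forming the methyl group in the same operation.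

## Roads not taken

**Alternative 1:** The cut is C3–N2 alone. The racemic naphthofuranol A2, which already carries the N-(2-silyloxyethyl)benzamide, would be oxidised to the ortho-quinone methide, and a chiral phosphoric acid would guide the amide nitrogen onto C3 to give silyl ether A1. The merits are real: both enantiomers of A2 converge, the stereocentre comes from a catalyst and not a resolution, the nitrogen substituent is in place, and no carbon has to be excised. On step count and material economy this road is better than the chosen one. Its weak points are mechanistic. A secondary amide is a poor and ambident nucleophile (attack through oxygen gives an iminolactone), and C3 is tetrasubstituted between two ortho-substituted arenes. The oxidant must spare an electron-rich naphthol. Above all, A1 is itself an ortho-hydroxybenzyl N,O-ketal that the same acid can reopen, so the enantiomeric purity rests on kinetic control of a reversible C–N bond. Against the shorter sequence the chosen plan sets a C3–N bond made by a stereospecific 1,2-shift, with no planar C3 after the resolution.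

**Alternative 2:** Three bonds (C7a–C1, C3a–C3, N2–C1) would form at once. A fluoride-generated methoxy-substituted aryne takes up an isocyanide at the carbon remote from the methoxy group, the aryl anion next to the methoxy group adds to the imidate carbon of cyclic imidate A4, and the nitrogen anion closes on the nitrilium carbon to give amidine A3. The polarity of the aryne fits the required regiochemistry, and no other plan here matches its convergence. The weak points: an aryl imidate C=N is a far poorer acceptor for a hindered aryl anion than the aldehydes, activated ketones and sulfonyl imines that such couplings normally use. A3 is formed as a racemate, so a resolution is needed here too, which means the chosen plan has no advantage in stereocontrol. The amidine must still be hydrolysed to the lactam and the tert-butyl group lost, and that calls for acid and heat on an acid-labile N,O-ketal. The chosen plan answers the better convergence with close precedent for every step and a resolution placed where the centre cannot racemise.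

**Alternative 3:** The C3–C8′ and C3–O bonds would form in one operation. A 1,2-naphthalyne (triple bond C7′–C8′) inserts the methoxy-flanked carbonyl of imide A6 (O to C7′, C3 to C8′), and the peri oxide closes on C3 to give A5, one hydrogenolysis from the target. This is the shortest road on paper, and the side chain arrives with the imide. The weak points are selectivity and access. Aryne insertion into C=O is established for formamides but barely for imides. The more hindered of two imide carbonyls must react, and with one orientation on an unsymmetrical naphthalyne. The aryne precursor (an ortho-silyl triflate bearing a free peri oxygen and the methyl group) needs a long synthesis of its own. A5 is racemic and already has the labile free phenol, so it can only be resolved at the most fragile stage. The chosen plan is much longer; in return the regiochemistry of every bond is fixed by the connectivity of an isolable intermediate, and the resolution is done on a compound that cannot racemise.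

Key step: step 14

Remark: in the text the lactam is numbered C1 (carbonyl), N2, C3 (spiro carbon), whereas the systematic spiro names number the spiro atom as C1. The spiro carbon is R in 20–25, 28 and 29 (ranking O > N or carbonyl C > ring-A carbon > naphthalene carbon). Which fraction of step 12 carries R is to be settled by anomalous-dispersion X-ray analysis. Compounds 1, 2, 7, 8 and 26 are taken as purchasable.

## Steps

Step 1
Reactants: 1 4-methoxy-1-indanone; 2 diethyl oxalate
Product: 4 2-(carboxymethyl)-3-methoxybenzoic acid, via 2-ethoxalyl indanone 3 (not isolated)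
Conditions: NaOEt, EtOH, 0 °C → rt; then 30% H2O2, aq KOH, 0 °C → rt; HCl to pH 1
Reagents that add atoms: hydrogen peroxide, OO; potassium hydroxide, [K+].[OH-]
Why: A crossed Claisen condensation puts an oxalyl group on C2 of the indanone, and alkaline hydrogen peroxide then cleaves the 1,2,4-tricarbonyl array on both sides of C2 (oxidative cleavage), the standard degradation of 1-indanones to homophthalic acids; the methoxy group ends up next to the acetic acid arm.

Step 2
Reactants: 4 2-(carboxymethyl)-3-methoxybenzoic acid
Product: 5 5-methoxyisoquinoline-1,3(2H,4H)-dione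
Conditions: urea, 1,2-dichlorobenzene, 175 °C
Reagents that add atoms: urea, NC(N)=O
Why: Thermal imide formation from a 1,5-diacid and urea (ammonia source, then cyclodehydration), the classical route to homophthalimides.

Step 3
Reactants: 5 5-methoxyisoquinoline-1,3(2H,4H)-dione
Product: 6 5-methoxyisoquinoline-1,3,4(2H)-trione
Conditions: SeO2, 1,4-dioxane/H2O, 100 °C
Reagents that add atoms: selenium dioxide, O=[Se]=O
Why: Riley oxidation of a methylene that is both benzylic and α to the imide carbonyl; it is the only enolisable position in 5.

Step 4
Reactants: 7 4-(benzyloxy)benzaldehyde; 8 dimethyl succinate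
Product: 9 (E)-4-[4-(benzyloxy)phenyl]-3-(methoxycarbonyl)but-3-enoic acid
Conditions: NaOMe, MeOH, reflux; then aq HCl
Reagents that add atoms: none
Why: Stobbe condensation; the lactone intermediate opens to the half-ester with the aryl group cis to the acetic acid arm, the geometry needed for ring closure.

Step 5
Reactants: 9 (E)-4-[4-(benzyloxy)phenyl]-3-(methoxycarbonyl)but-3-enoic acid
Product: 10 methyl 4-acetoxy-6-(benzyloxy)naphthalene-2-carboxylate
Conditions: Ac2O, NaOAc, 140 °C
Reagents that add atoms: acetic anhydride, CC(=O)OC(C)=O
Why: The mixed anhydride acylates the ring ortho to the side chain (intramolecular Friedel–Crafts acylation) and the naphthol is trapped as its acetate; cyclisation para-disposes the benzyloxy group so that it becomes O7′ of the target.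

Step 6
Reactants: 10 methyl 4-acetoxy-6-(benzyloxy)naphthalene-2-carboxylate
Product: 11 7-(benzyloxy)-3-(hydroxymethyl)naphthalen-1-ol
Conditions: LiAlH4, THF, 0 °C → rt
Reagents that add atoms: none
Why: Hydride reduction of the ester to the primary alcohol with concurrent cleavage of the aryl acetate; the benzyl ether is inert.

Step 7
Reactants: 11 7-(benzyloxy)-3-(hydroxymethyl)naphthalen-1-ol
Product: 12 [4-acetoxy-6-(benzyloxy)naphthalen-2-yl]methyl acetate
Conditions: Ac2O, pyridine, DMAP (cat.), CH2Cl2, rt
Reagents that add atoms: acetic anhydride, CC(=O)OC(C)=O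
Why: Exhaustive O-acetylation; the aryl acetate is the group that will silence the O1′ ring, and the benzylic acetate is a hydrogenolysable leaving group.

Step 8
Reactants: 12 [4-acetoxy-6-(benzyloxy)naphthalen-2-yl]methyl acetate
Product: 13 7-hydroxy-3-methylnaphthalen-1-yl acetate
Conditions: H2 (1 atm), Pd/C (10 wt %), EtOAc, rt
Reagents that add atoms: none
Why: Hydrogenolysis cleaves the benzyl ether and the naphthylmethyl acetate (giving the methyl group) in one operation, while the aryl acetate is untouched; this differentiates the two naphthol oxygens without a separate protection step.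

Step 9
Reactants: 6 5-methoxyisoquinoline-1,3,4(2H)-trione; 13 7-hydroxy-3-methylnaphthalen-1-yl acetate
Product: 14 8-(4-hydroxy-5-methoxy-1,3-dioxo-1,2,3,4-tetrahydroisoquinolin-4-yl)-7-hydroxy-3-methylnaphthalen-1-yl acetate (racemic)
Conditions: TsOH·H2O (10 mol %), (CF3)2CHOH/CH2Cl2, 0 °C → rt
Reagents that add atoms: none
Why: Friedel–Crafts hydroxyalkylation of a β-naphthol at its adjacent α-position by a ketone activated by a neighbouring carbonyl, as with isatins and ninhydrin; the free 7-hydroxyl directs to C8′ and the acetylated ring is much less nucleophilic, so C2′ and C4′ stay out.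

Step 10
Reactants: 14 8-(4-hydroxy-5-methoxy-1,3-dioxo-1,2,3,4-tetrahydroisoquinolin-4-yl)-7-hydroxy-3-methylnaphthalen-1-yl acetate
Product: 17 3′-hydroxy-5-methoxy-7′-methyl-1H,2′H-spiro[isoquinoline-4,2′-naphtho[1,8-bc]furan]-1,3(2H)-dione (racemic), via deacetylated triol 15 (not isolated), via ortho-quinone methide 16 (not isolated)
Conditions: HCl (1.25 M in MeOH), 40 °C; then MsOH (20 mol %), ClCH2CH2Cl, 50 °C
Reagents that add atoms: none
Why: Acid transesterification frees the peri hydroxyl, the tertiary benzylic alcohol ortho to the naphthol ionises to quinone methide 16, and the peri oxygen closes the five-membered ether, as in the known acid cyclisations of 8-(1-hydroxyalkyl)-1-naphthols; the stereocentre forms here as the racemate, and the imide ring keeps the ring-A carboxyl from capturing the cation as a phthalide.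

Step 11
Reactants: 17 3′-hydroxy-5-methoxy-7′-methyl-1H,2′H-spiro[isoquinoline-4,2′-naphtho[1,8-bc]furan]-1,3(2H)-dione
Product: 19 [3′-(benzyloxy)-5-methoxy-7′-methyl-1,3-dioxo-1H,2′H-spiro[isoquinoline-4,2′-naphtho[1,8-bc]furan]-2(3H)-yl]methyl pivalate (racemic), via N-pivaloyloxymethyl phenol 18 (not isolated)
Conditions: K2CO3 (1.05 equiv), ClCH2OC(O)CMe3, DMF, 0 °C; then K2CO3, BnBr, Bu4NI (cat.), rt
Reagents that add atoms: chloromethyl pivalate, CC(C)(C)C(=O)OCCl; benzyl bromide, BrCc1ccccc1
Why: In DMF the imide N–H is the more acidic site by several pK units, so one equivalent of carbonate and chloromethyl pivalate cap nitrogen first (standard pivaloyloxymethyl protection of an imide); the hindered naphthol is then benzylated (Williamson etherification), which closes the quinone methide channel and fixes the configuration of the spiro centre.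

Step 12
Reactants: 19 racemic N-pivaloyloxymethyl O-benzyl spiro imide
Product: 20 (R)-[3′-(benzyloxy)-5-methoxy-7′-methyl-1,3-dioxo-1H,2′H-spiro[isoquinoline-4,2′-naphtho[1,8-bc]furan]-2(3H)-yl]methyl pivalate
Conditions: preparative supercritical-fluid chromatography, amylose tris(3,5-dimethylphenylcarbamate) phase, CO2/MeOH
Reagents that add atoms: none
Why: Resolution by chromatography on a chiral stationary phase; 19 is neutral, rigid and has no ionisable route to racemisation, so this is where the single enantiomer is taken, and every later step leaves the four bonds at the spiro carbon intact or replaces one with retention.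

Step 13
Reactants: 20 (R)-N-pivaloyloxymethyl O-benzyl spiro imide
Product: 22 (R)-2-[3-(benzyloxy)-2-carbamoyl-7-methyl-2H-naphtho[1,8-bc]furan-2-yl]-3-methoxybenzoic acid, via ring-opened N-pivaloyloxymethyl amide acid 21 (not isolated)
Conditions: LiOH·H2O, THF/H2O, 0 °C → rt; then 1 M HCl to pH 3, 0 °C
Reagents that add atoms: lithium hydroxide, [Li+].[OH-]
Why: Hydroxide opens the N-alkyl imide at the unhindered aroyl carbonyl and not at the carbonyl shielded by the quaternary spiro centre; the resulting N-(acyloxymethyl)amide then loses pivalate and formaldehyde under the same conditions (the usual basic removal of this group) to leave the primary amide, and no bond to the stereocentre is touched.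

Step 14
Reactants: 22 (R)-2-[3-(benzyloxy)-2-carbamoyl-7-methyl-2H-naphtho[1,8-bc]furan-2-yl]-3-methoxybenzoic acid
Product: 25 (R)-3′-(benzyloxy)-7-methoxy-7′-methyl-2′H-spiro[isoindoline-1,2′-naphtho[1,8-bc]furan]-3-one, via isocyanato acid 23 (not isolated), via seven-membered carbamic carboxylic anhydride 24 (not isolated)
Conditions: PhI(OAc)2, 2,6-lutidine, MeCN (dry), 0 → 45 °C
Reagents that add atoms: none
Why: The trivalent iodine reagent converts the primary amide into an N-iodane, and loss of iodobenzene triggers the Hofmann rearrangement: the fully substituted, oxygen-bearing carbon migrates from the carbonyl carbon to nitrogen in a concerted 1,2-shift, which is why the configuration is retained. The ortho carboxylate then adds to isocyanate 23 to give the cyclic mixed anhydride 24, and the carbamate nitrogen acylates at the aroyl carbon C1 with loss of CO2. Both halves are known reaction types: Hofmann rearrangement of α-alkoxy amides with trivalent iodine, and decarboxylative amide formation from an isocyanate and a carboxylic acid. Ring B is closed by contraction of the seven-membered anhydride to the five-membered lactam (5-exo-trig attack of nitrogen on the aroyl carbonyl). No stereocentre is created; the existing one is transferred. The step needs capture by the internal acid and not by acetate or water; the ortho placement (seven-membered cyclisation), dry solvent and the lutidine-generated carboxylate provide for this. It also needs the oxidant to spare the naphthalene; the benzyl ether on O7′ and acetate ligands on iodine in MeCN provide for that. Lutidine also keeps the medium too weakly acidic to ionise the new N,O-ketal.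

Step 15
Reactants: 26 2-(benzyloxy)ethanol
Product: 27 2-(benzyloxy)ethyl trifluoromethanesulfonate
Conditions: Tf2O, 2,6-lutidine, CH2Cl2, −78 °C; cold aqueous wash, used at once
Reagents that add atoms: trifluoromethanesulfonic anhydride, O=S(=O)(OS(=O)(=O)C(F)(F)F)C(F)(F)F
Why: Standard triflation of a primary alcohol; it supplies an electrophile that alkylates at −78 °C.

Step 16
Reactants: 25 (R)-spiro lactam benzyl ether; 27 2-(benzyloxy)ethyl trifluoromethanesulfonate
Product: 28 (R)-3′-(benzyloxy)-2-[2-(benzyloxy)ethyl]-7-methoxy-7′-methyl-2′H-spiro[isoindoline-1,2′-naphtho[1,8-bc]furan]-3-one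
Conditions: NaN(SiMe3)2, THF, −78 °C; then 27, −78 → −40 °C
Reagents that add atoms: none
Why: N-alkylation of a lactam sodium salt; the triflate consumes the amidate at low temperature before it can expel the peri aryloxide (which would racemise C3), and the tight sodium ion pair in THF favours nitrogen over oxygen.

Step 17
Reactants: 28 (R)-bis-benzyl ether
Product: 29 (R)-3′-hydroxy-2-(2-hydroxyethyl)-7-methoxy-7′-methyl-2′H-spiro[isoindoline-1,2′-naphtho[1,8-bc]furan]-3-one
Conditions: H2 (1 atm), Pd/C (10 wt %), EtOAc, rt
Reagents that add atoms: none
Why: Hydrogenolysis of the aryl and the alkyl benzyl ether under neutral conditions; with neither acid nor base present, neither the N-acyliminium nor the quinone methide route to racemisation is open.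

## Compound list

1 | 4-methoxy-1-indanone | COc1cccc2c1CCC2=O | starting material
2 | diethyl oxalate | CCOC(=O)C(=O)OCC | starting material
3 | ethyl 2-(4-methoxy-1-oxo-2,3-dihydro-1H-inden-2-yl)-2-oxoacetate | CCOC(=O)C(=O)C1Cc2c(OC)cccc2C1=O | intermediate
4 | 2-(carboxymethyl)-3-methoxybenzoic acid | COc1cccc(C(=O)O)c1CC(=O)O | intermediate
5 | 5-methoxyisoquinoline-1,3(2H,4H)-dione | COc1cccc2c1CC(=O)NC2=O | intermediate
6 | 5-methoxyisoquinoline-1,3,4(2H)-trione | COc1cccc2c1C(=O)C(=O)NC2=O | intermediate
7 | 4-(benzyloxy)benzaldehyde | O=Cc1ccc(OCc2ccccc2)cc1 | starting material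
8 | dimethyl succinate | COC(=O)CCC(=O)OC | starting material
9 | (E)-4-[4-(benzyloxy)phenyl]-3-(methoxycarbonyl)but-3-enoic acid | COC(=O)/C(CC(=O)O)=C/c1ccc(OCc2ccccc2)cc1 | intermediate
10 | methyl 4-acetoxy-6-(benzyloxy)naphthalene-2-carboxylate | COC(=O)c1cc(OC(C)=O)c2cc(OCc3ccccc3)ccc2c1 | intermediate
11 | 7-(benzyloxy)-3-(hydroxymethyl)naphthalen-1-ol | OCc1cc(O)c2cc(OCc3ccccc3)ccc2c1 | intermediate
12 | [4-acetoxy-6-(benzyloxy)naphthalen-2-yl]methyl acetate | CC(=O)OCc1cc(OC(C)=O)c2cc(OCc3ccccc3)ccc2c1 | intermediate
13 | 7-hydroxy-3-methylnaphthalen-1-yl acetate | CC(=O)Oc1cc(C)cc2ccc(O)cc12 | intermediate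
14 | 8-(4-hydroxy-5-methoxy-1,3-dioxo-1,2,3,4-tetrahydroisoquinolin-4-yl)-7-hydroxy-3-methylnaphthalen-1-yl acetate (racemic) | COc1cccc2c1C(O)(c1c(O)ccc3cc(C)cc(OC(C)=O)c13)C(=O)NC2=O | intermediate
15 | 4-(2,8-dihydroxy-6-methylnaphthalen-1-yl)-4-hydroxy-5-methoxyisoquinoline-1,3(2H,4H)-dione (racemic) | COc1cccc2c1C(O)(c1c(O)ccc3cc(C)cc(O)c13)C(=O)NC2=O | intermediate
16 | 4-(8-hydroxy-6-methyl-2-oxonaphthalen-1(2H)-ylidene)-5-methoxyisoquinoline-1,3(2H,4H)-dione | COc1cccc2c1C(=C1C(=O)C=Cc3cc(C)cc(O)c31)C(=O)NC2=O | intermediate
17 | 3′-hydroxy-5-methoxy-7′-methyl-1H,2′H-spiro[isoquinoline-4,2′-naphtho[1,8-bc]furan]-1,3(2H)-dione (racemic) | COc1cccc2c1C1(Oc3cc(C)cc4ccc(O)c1c34)C(=O)NC2=O | intermediate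
18 | [3′-hydroxy-5-methoxy-7′-methyl-1,3-dioxo-1H,2′H-spiro[isoquinoline-4,2′-naphtho[1,8-bc]furan]-2(3H)-yl]methyl pivalate (racemic) | COc1cccc2c1C1(Oc3cc(C)cc4ccc(O)c1c34)C(=O)N(COC(=O)C(C)(C)C)C2=O | intermediate
19 | [3′-(benzyloxy)-5-methoxy-7′-methyl-1,3-dioxo-1H,2′H-spiro[isoquinoline-4,2′-naphtho[1,8-bc]furan]-2(3H)-yl]methyl pivalate (racemic) | COc1cccc2c1C1(Oc3cc(C)cc4ccc(OCc5ccccc5)c1c34)C(=O)N(COC(=O)C(C)(C)C)C2=O | intermediate
20 | (R)-[3′-(benzyloxy)-5-methoxy-7′-methyl-1,3-dioxo-1H,2′H-spiro[isoquinoline-4,2′-naphtho[1,8-bc]furan]-2(3H)-yl]methyl pivalate | COc1cccc2c1[C@@]1(Oc3cc(C)cc4ccc(OCc5ccccc5)c1c34)C(=O)N(COC(=O)C(C)(C)C)C2=O | intermediate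
21 | (R)-2-[3-(benzyloxy)-7-methyl-2-({[(pivaloyloxy)methyl]amino}carbonyl)-2H-naphtho[1,8-bc]furan-2-yl]-3-methoxybenzoic acid | COc1cccc(C(=O)O)c1[C@@]1(Oc2cc(C)cc3ccc(OCc4ccccc4)c1c23)C(=O)NCOC(=O)C(C)(C)C | intermediate
22 | (R)-2-[3-(benzyloxy)-2-carbamoyl-7-methyl-2H-naphtho[1,8-bc]furan-2-yl]-3-methoxybenzoic acid | COc1cccc(C(=O)O)c1[C@@]1(Oc2cc(C)cc3ccc(OCc4ccccc4)c1c23)C(N)=O | intermediate
23 | (R)-2-[3-(benzyloxy)-2-isocyanato-7-methyl-2H-naphtho[1,8-bc]furan-2-yl]-3-methoxybenzoic acid | COc1cccc(C(=O)O)c1[C@@]1(Oc2cc(C)cc3ccc(OCc4ccccc4)c1c23)N=C=O | intermediate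
24 | (R)-3′-(benzyloxy)-6-methoxy-7′-methyl-2′H-spiro[2,4-benzoxazepine-5,2′-naphtho[1,8-bc]furan]-1,3(4H)-dione | COc1cccc2c1[C@@]1(Oc3cc(C)cc4ccc(OCc5ccccc5)c1c34)NC(=O)OC2=O | intermediate
25 | (R)-3′-(benzyloxy)-7-methoxy-7′-methyl-2′H-spiro[isoindoline-1,2′-naphtho[1,8-bc]furan]-3-one | COc1cccc2c1[C@@]1(Oc3cc(C)cc4ccc(OCc5ccccc5)c1c34)NC2=O | intermediate
26 | 2-(benzyloxy)ethanol | OCCOCc1ccccc1 | starting material
27 | 2-(benzyloxy)ethyl trifluoromethanesulfonate | O=S(=O)(OCCOCc1ccccc1)C(F)(F)F | intermediate
28 | (R)-3′-(benzyloxy)-2-[2-(benzyloxy)ethyl]-7-methoxy-7′-methyl-2′H-spiro[isoindoline-1,2′-naphtho[1,8-bc]furan]-3-one | COc1cccc2c1[C@@]1(Oc3cc(C)cc4ccc(OCc5ccccc5)c1c34)N(CCOCc6ccccc6)C2=O | intermediate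
29 | (R)-3′-hydroxy-2-(2-hydroxyethyl)-7-methoxy-7′-methyl-2′H-spiro[isoindoline-1,2′-naphtho[1,8-bc]furan]-3-one | COc1cccc2c1[C@@]1(Oc3cc(C)cc4ccc(O)c1c34)N(CCO)C2=O | target

## Step count and least certain steps

Total: 17 steps. Longest linear sequence: 13 steps (steps 4–14, 16 and 17, from aldehyde 7).

**Step 14 (key step).** The isocyanate may be intercepted by acetate or adventitious water faster than by the ortho carboxylate, which would expose a free α-aryloxy amine that collapses; the trivalent iodine reagent may also oxidise the electron-rich naphthalene. The fallback separates rearrangement and ring closure. It sets out from 22: esterification with Me3SiCHN2 gives methyl (R)-2-[3-(benzyloxy)-2-carbamoyl-7-methyl-2H-naphtho[1,8-bc]furan-2-yl]-3-methoxybenzoate F1. Hofmann rearrangement with PhI(OAc)2 in MeOH traps the isocyanate as the methyl carbamate F2. LiN(SiMe3)2 at −78 °C closes the carbamate nitrogen onto the ester to give the N-(methoxycarbonyl) lactam F3, and Mg(OMe)2 in MeOH removes the exocyclic carbamate. The route is rejoined at 25.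

**Step 9.** Conversion may stall because the crowded adduct (carbinol between a methoxy-flanked ring and a naphthalene carbon with ortho hydroxyl and peri acetoxy groups) reverts by retro-Friedel–Crafts reaction. The fallback makes the bond irreversibly with an organometallic. It sets out from 13: NBS gives 8-bromo-7-hydroxy-3-methylnaphthalen-1-yl acetate F4, BnBr and K2CO3 give the benzyl ether F5, and K2CO3 in MeOH frees 7-(benzyloxy)-8-bromo-3-methylnaphthalen-1-ol F6. Deprotonation with iPrMgCl, bromine–lithium exchange with n-BuLi and addition to the chloromagnesium salt of 6 give the carbinol F7, which MsOH closes to the O-benzyl spiro imide F8. Chloromethyl pivalate and K2CO3 then cap the nitrogen, and the route is rejoined at 19.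

**Step 11.** The first alkylation may not discriminate, giving mixtures of N- and O-alkylated material. The fallback uses the chemoselectivity of silylation. It sets out from 17: TBSCl and imidazole give the aryl silyl ether F9 (the imide N–H does not react), chloromethyl pivalate and K2CO3 give the N-protected silyl ether F10, and CsF with BnBr in DMF exchanges silyl for benzyl in one flask. The route is rejoined at 19.

**Step 13.** Hydroxide may attack the carbonyl next to the spiro centre (more electrophilic through the α-oxygen, though more hindered), which would give the isomeric benzamide and C3-carboxylic acid. The fallback turns that preference to advantage. It sets out from 20: exhaustive hydrolysis (KOH, EtOH/H2O, 90 °C) gives the diacid F11, Ac2O gives the cyclic anhydride F12, and NH3 in THF at −40 °C opens it at the same, intrinsically more reactive carbonyl, placing the amide on the spiro-side carbon. The route is rejoined at 22.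

**Step 16.** The amidate may expel the peri aryloxide before it is alkylated (racemisation or loss of ring C), or alkylate on oxygen. The fallback avoids the anion. It sets out from 25: Rh2(OAc)4-catalysed N–H insertion of ethyl diazoacetate gives the N-(ethoxycarbonylmethyl) lactam F13, LiBH4 reduces the ester to the N-(2-hydroxyethyl) lactam benzyl ether F14, and hydrogenolysis as in step 17 removes the remaining benzyl group. The route is rejoined at 29.

**Step 17.** During the longer exposure that the aliphatic benzyl ether needs, hydrogenolysis of the doubly benzylic spiro C–O bond may set in. The fallback leaves only the fast aryl benzyl ether to hydrogen. It sets out from 25: alkylation as in step 16 with 2-(tert-butyldimethylsilyloxy)ethyl trifluoromethanesulfonate F15 (from the silyloxyethanol and Tf2O) gives the N-(2-silyloxyethyl) lactam benzyl ether F16. A brief hydrogenolysis gives the phenol F17, and Bu4NF buffered with AcOH removes the silyl group. The route is rejoined at 29.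

## Further compounds

F1 | step 14 | methyl (R)-2-[3-(benzyloxy)-2-carbamoyl-7-methyl-2H-naphtho[1,8-bc]furan-2-yl]-3-methoxybenzoate | COC(=O)c1cccc(OC)c1[C@@]1(Oc2cc(C)cc3ccc(OCc4ccccc4)c1c23)C(N)=O
F2 | step 14 | methyl (R)-2-{3-(benzyloxy)-2-[(methoxycarbonyl)amino]-7-methyl-2H-naphtho[1,8-bc]furan-2-yl}-3-methoxybenzoate | COC(=O)c1cccc(OC)c1[C@@]1(Oc2cc(C)cc3ccc(OCc4ccccc4)c1c23)NC(=O)OC
F3 | step 14 | methyl (R)-3′-(benzyloxy)-7-methoxy-7′-methyl-3-oxo-2′H-spiro[isoindoline-1,2′-naphtho[1,8-bc]furan]-2-carboxylate | COc1cccc2c1[C@@]1(Oc3cc(C)cc4ccc(OCc5ccccc5)c1c34)N(C(=O)OC)C2=O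
F4 | step 9 | 8-bromo-7-hydroxy-3-methylnaphthalen-1-yl acetate | CC(=O)Oc1cc(C)cc2ccc(O)c(Br)c12
F5 | step 9 | 7-(benzyloxy)-8-bromo-3-methylnaphthalen-1-yl acetate | CC(=O)Oc1cc(C)cc2ccc(OCc3ccccc3)c(Br)c12
F6 | step 9 | 7-(benzyloxy)-8-bromo-3-methylnaphthalen-1-ol | Cc1cc(O)c2c(Br)c(OCc3ccccc3)ccc2c1
F7 | step 9 | 4-[2-(benzyloxy)-8-hydroxy-6-methylnaphthalen-1-yl]-4-hydroxy-5-methoxyisoquinoline-1,3(2H,4H)-dione (racemic) | COc1cccc2c1C(O)(c1c(OCc4ccccc4)ccc3cc(C)cc(O)c13)C(=O)NC2=O
F8 | step 9 | 3′-(benzyloxy)-5-methoxy-7′-methyl-1H,2′H-spiro[isoquinoline-4,2′-naphtho[1,8-bc]furan]-1,3(2H)-dione (racemic) | COc1cccc2c1C1(Oc3cc(C)cc4ccc(OCc5ccccc5)c1c34)C(=O)NC2=O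
F9 | step 11 | 3′-[(tert-butyldimethylsilyl)oxy]-5-methoxy-7′-methyl-1H,2′H-spiro[isoquinoline-4,2′-naphtho[1,8-bc]furan]-1,3(2H)-dione (racemic) | COc1cccc2c1C1(Oc3cc(C)cc4ccc(O[Si](C)(C)C(C)(C)C)c1c34)C(=O)NC2=O
F10 | step 11 | {3′-[(tert-butyldimethylsilyl)oxy]-5-methoxy-7′-methyl-1,3-dioxo-1H,2′H-spiro[isoquinoline-4,2′-naphtho[1,8-bc]furan]-2(3H)-yl}methyl pivalate (racemic) | COc1cccc2c1C1(Oc3cc(C)cc4ccc(O[Si](C)(C)C(C)(C)C)c1c34)C(=O)N(COC(=O)C(C)(C)C)C2=O
F11 | step 13 | (R)-3-(benzyloxy)-2-(2-carboxy-6-methoxyphenyl)-7-methyl-2H-naphtho[1,8-bc]furan-2-carboxylic acid | COc1cccc(C(=O)O)c1[C@@]1(Oc2cc(C)cc3ccc(OCc4ccccc4)c1c23)C(=O)O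
F12 | step 13 | (R)-3′-(benzyloxy)-5-methoxy-7′-methyl-2′H-spiro[isochromane-4,2′-naphtho[1,8-bc]furan]-1,3-dione | COc1cccc2c1[C@@]1(Oc3cc(C)cc4ccc(OCc5ccccc5)c1c34)C(=O)OC2=O
F13 | step 16 | ethyl (R)-2-[3′-(benzyloxy)-7-methoxy-7′-methyl-3-oxo-2′H-spiro[isoindoline-1,2′-naphtho[1,8-bc]furan]-2-yl]acetate | COc1cccc2c1[C@@]1(Oc3cc(C)cc4ccc(OCc5ccccc5)c1c34)N(CC(=O)OCC)C2=O
F14 | step 16 | (R)-3′-(benzyloxy)-2-(2-hydroxyethyl)-7-methoxy-7′-methyl-2′H-spiro[isoindoline-1,2′-naphtho[1,8-bc]furan]-3-one | COc1cccc2c1[C@@]1(Oc3cc(C)cc4ccc(OCc5ccccc5)c1c34)N(CCO)C2=O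
F15 | step 17 | 2-[(tert-butyldimethylsilyl)oxy]ethyl trifluoromethanesulfonate | CC(C)(C)[Si](C)(C)OCCOS(=O)(=O)C(F)(F)F
F16 | step 17 | (R)-3′-(benzyloxy)-2-{2-[(tert-butyldimethylsilyl)oxy]ethyl}-7-methoxy-7′-methyl-2′H-spiro[isoindoline-1,2′-naphtho[1,8-bc]furan]-3-one | COc1cccc2c1[C@@]1(Oc3cc(C)cc4ccc(OCc5ccccc5)c1c34)N(CCO[Si](C)(C)C(C)(C)C)C2=O
F17 | step 17 | (R)-2-{2-[(tert-butyldimethylsilyl)oxy]ethyl}-3′-hydroxy-7-methoxy-7′-methyl-2′H-spiro[isoindoline-1,2′-naphtho[1,8-bc]furan]-3-one | COc1cccc2c1[C@@]1(Oc3cc(C)cc4ccc(O)c1c34)N(CCO[Si](C)(C)C(C)(C)C)C2=O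
A1 | alternative 1 | O-silyl ether of the target (product of the quinone methide lactam closure) | COc1cccc2c1[C@@]1(Oc3cc(C)cc4ccc(O)c1c34)N(CCO[Si](C)(C)C(C)(C)C)C2=O
A2 | alternative 1 | N-{2-[(tert-butyldimethylsilyl)oxy]ethyl}-2-(3-hydroxy-7-methyl-2H-naphtho[1,8-bc]furan-2-yl)-3-methoxybenzamide (racemic) | COc1cccc(C(=O)NCCO[Si](C)(C)C(C)(C)C)c1C1Oc2cc(C)cc3ccc(O)c1c23
A3 | alternative 2 | spiro N-tert-butyl amidine of the protected target (formed as racemate, target-configured enantiomer drawn) | COc1cccc2c1[C@@]1(Oc3cc(C)cc4ccc(OCc5ccccc5)c1c34)N(CCO[Si](C)(C)C(C)(C)C)C2=NC(C)(C)C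
A4 | alternative 2 | 3-(benzyloxy)-N-{2-[(tert-butyldimethylsilyl)oxy]ethyl}-7-methyl-2H-naphtho[1,8-bc]furan-2-imine | CC(C)(C)[Si](C)(C)OCCN=C1Oc2cc(C)cc3ccc(OCc4ccccc4)c1c23
A5 | alternative 3 | side-chain O-benzyl ether of the target (formed as racemate, target-configured enantiomer drawn) | COc1cccc2c1[C@@]1(Oc3cc(C)cc4ccc(O)c1c34)N(CCOCc3ccccc3)C2=O
A6 | alternative 3 | 2-[2-(benzyloxy)ethyl]-4-methoxyisoindoline-1,3-dione | COc1cccc2C(=O)N(CCOCc3ccccc3)C(=O)c12
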